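The whole plan depends on disconnecting the ring-fusion bond C1–C5 (C1 = quaternary C–Me, C5 = fusion CH). C6, the carbon bearing the anisate, is the direct neighbour of C5. A C6 carbonyl therefore marks the cyclopentane–cycloheptene bicycle as the outcome of a 1,2-alkyl shift in a methyl-decalin where C1 was attached to C6. In one operation the C6 alkoxide and a departing C5 mesylate drive a semipinacol shift of C1 from C6 to C5. This shrinks ring B to the cyclopentane, enlarges ring A to the cycloheptenone and fixes C5. Precursor 17 is a cis-decalin made from (S)-Wieland–Miescher ketone, carrying 4β-OTES, 5β-OMs, free 6β-OH, 10α-OTBS and the C8=C9 methyl alkene.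

Key step: step 12

**Conventions and remarks on the chemistry**
- The atom numbers of the target are kept for every intermediate: C1 (quaternary, Me), C2, C3 (CH2), C4, C5, C6, C7 (CH2), C8 (bears Me), C9, C10.
- In the decalins, ring A = C1-C6-C7-C8-C9-C10 and ring B = C1-C2-C3-C4-C5-C6.
- β is the face of the C1 methyl group and α is the opposite face. TBS = tert-butyldimethylsilyl, TES = triethylsilyl, Ms = methanesulfonyl.
- The target reads 1β-Me, 4β-OH/4α-iPr, 5α-H, 6α-O-anisoyl, 10α-OH.
- Compounds 17 and 19 were checked centre by centre. Inversion at C5 and retention at C1 lead from 17 to 19 and on to the target, and (S)-1 carries the correct C1 configuration. No structure needs changing.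
- An external hydride is expected to reach a C10 carbonyl anti to the neighbouring angular methyl, as in borohydride reduction of 1. It is also expected to reach the C6 ketone of 19 from the α face. These attacks would give 10β-OH and 6β-OH, which are the wrong epimers.
- Both carbinol centres are therefore set by hydroxyl-directed hydride delivery on the β face (steps 10 and 14).
- The 4β-oxygen must be free for the directed osmylation, which is why its protecting group is exchanged.
- Assumption: transient centres (C8 in 8 and 9; C9 and S in 6 and 9) are left undefined because they are erased in the same flask.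

**Step 1**
Reactants: 1 (S)-Wieland–Miescher ketone
Product: 2 1-methyl-Δ5(6)-octalin-4β,10β-diol
Conditions: NaBH4, CeCl3·7H2O, MeOH, −78 → 0 °C
Reagents that add atoms: none
Why: Luche reduction: cerium-assisted 1,2-hydride addition reaches both carbonyls from the α face, opposite the axial C1 methyl, so the enone gives the equatorial 4β-allylic alcohol (the steroid 4-en-3-one to 3β-ol pattern) and C10 gives the 10β-alcohol, whose centre is erased in step 3.

**Step 2**
Reactants: 2 1-methyl-Δ5(6)-octalin-4β,10β-diol
Product: 3 4β-(TBS-oxy)-1-methyl-Δ5(6)-octalin-10β-ol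
Conditions: TBSCl (1.05 equiv), imidazole, DMF, 0 °C
Reagents that add atoms: tert-butyldimethylsilyl chloride, CC(C)(C)[Si](C)(C)Cl
Why: Sterically controlled silyl ether formation: the allylic C4–OH has only CH2 and CH= neighbours whereas C10–OH is neopentylic next to quaternary C1, so one equivalent of TBSCl should stop at the C4 ether.

**Step 3**
Reactants: 3 4β-(TBS-oxy)-1-methyl-Δ5(6)-octalin-10β-ol
Product: 4 4β-(TBS-oxy)-1-methyl-Δ5(6)-octalin-10-one
Conditions: Dess–Martin periodinane, CH2Cl2, 0 °C → rt
Reagents that add atoms: none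
Why: Dess–Martin oxidation of the remaining secondary alcohol under neutral conditions leaves the allylic silyl ether and the C5=C6 alkene untouched.

**Step 4**
Reactants: 4 4β-(TBS-oxy)-1-methyl-Δ5(6)-octalin-10-one
Product: 7 4β-(TBS-oxy)-1-methyl-5(6),8(9)-dien-10-one (skipped dienone), via lithium enolate 5 (not isolated), via C9 sulfilimine 6 (not isolated)
Conditions: LiN(iPr)2, THF, −78 °C; then PhS(Cl)=NtBu, −78 °C
Reagents that add atoms: none
Why: Mukaiyama dehydrogenation: C9 is the only enolisable position because C1 is quaternary, enolate 5 attacks sulfur to give 6, and 6 loses the sulfenamide by a cyclic syn elimination already at −78 °C, which spares the base-sensitive doubly allylic C7 methylene of 7.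

**Step 5**
Reactants: 7 4β-(TBS-oxy)-1-methyl-5(6),8(9)-dien-10-one
Product: 10 4β-(TBS-oxy)-1,8-dimethyl-5(6),8(9)-dien-10-one, via 8-methyl lithium enolate 8 (not isolated), via 8-methyl C9 sulfilimine 9 (not isolated)
Conditions: Me2CuLi (CuI, MeLi), Et2O, −78 °C; then PhS(Cl)=NtBu, THF, −78 °C
Reagents that add atoms: lithium dimethylcuprate, [Li+].C[Cu-]C
Why: Gilman conjugate addition puts the methyl group on C8 and enolate 8 is dehydrogenated in the same flask by the Mukaiyama reagent (the known one-pot β-alkylation of enones): sulfur enters C9 trans to the new methyl, hence cis to H8 as the syn elimination requires, and the transient C8 centre vanishes.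

**Step 6**
Reactants: 10 4β-(TBS-oxy)-1,8-dimethyl-5(6),8(9)-dien-10-one
Product: 11 4β-hydroxy-1,8-dimethyl-5(6),8(9)-dien-10-one
Conditions: HF·pyridine, THF, 0 °C → rt
Reagents that add atoms: none
Why: Fluoride-mediated desilylation in a mildly acidic medium frees the 4β-OH needed as directing group without any base that could move the skipped diene into conjugation.

**Step 7**
Reactants: 11 4β-hydroxy-1,8-dimethyl-5(6),8(9)-dien-10-one
Product: 13 cis-decalin 4β,5β,6β-triol 8-en-10-one, via TMEDA osmate ester 12 (not isolated)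
Conditions: OsO4 (1.05 equiv), TMEDA, CH2Cl2, −78 °C; then HCl, MeOH, rt
Reagents that add atoms: osmium tetroxide, O=[Os](=O)(=O)=O
Why: Hydrogen-bond-directed dihydroxylation: the OsO4·TMEDA chelate accepts a hydrogen bond from the 4β-OH and adds suprafacially to the electron-rich C5=C6 bond on the β face (the electron-poor enone alkene is left alone), which sets 5β-OH and 6β-OH cis to the C1 methyl and creates the cis-decalin, after which methanolic HCl cleaves osmate 12.

**Step 8**
Reactants: 13 cis-decalin 4β,5β,6β-triol 8-en-10-one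
Product: 14 4β-(TES-oxy)-5β,6β-diol 8-en-10-one
Conditions: TESCl (1.0 equiv), imidazole, CH2Cl2, −20 °C
Reagents that add atoms: triethylsilyl chloride, CC[Si](Cl)(CC)CC
Why: Sterically controlled silylation: C4–OH adjoins a CH2 group whereas C5–OH is wedged between C4 and the fully substituted C6 and C6–OH is tertiary, so one equivalent of TESCl at low temperature should take C4–OH only.

**Step 9**
Reactants: 14 4β-(TES-oxy)-5β,6β-diol 8-en-10-one
Product: 15 4β-(TES-oxy)-5β-mesyloxy-6β-hydroxy 8-en-10-one
Conditions: MsCl, Et3N, CH2Cl2, 0 °C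
Reagents that add atoms: methanesulfonyl chloride, CS(=O)(=O)Cl
Why: Sulfonate ester formation at the only remaining secondary alcohol; the tertiary ring-fusion C6–OH does not react under these conditions.

**Step 10**
Reactants: 15 4β-(TES-oxy)-5β-mesyloxy-6β-hydroxy 8-en-10-one
Product: 16 4β-(TES-oxy)-5β-mesyloxy-8-ene-6β,10α-diol
Conditions: Me4NBH(OAc)3, MeCN/AcOH, −30 → −10 °C
Reagents that add atoms: none
Why: Evans–Saksena directed reduction: the 6β-OH exchanges onto boron and hands hydride to the β face of the 1,3-related C10 carbonyl through a six-membered transition state, giving the 10α-alcohol (anti to O6 and to the C1 methyl), while triacetoxyborohydride is too weak to reduce the hindered enone without this delivery.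

**Step 11**
Reactants: 16 4β-(TES-oxy)-5β-mesyloxy-8-ene-6β,10α-diol
Product: 17 cis-decalin hydroxy mesylate (4β-OTES, 5β-OMs, 6β-OH, 10α-OTBS, C8=C9)
Conditions: TBSOTf (1.1 equiv), 2,6-lutidine, CH2Cl2, −78 °C
Reagents that add atoms: tert-butyldimethylsilyl triflate, CC(C)(C)[Si](C)(C)OS(=O)(=O)C(F)(F)F
Why: Silyl triflate silylation of the only secondary alcohol at −78 °C; the C6–OH, tertiary and flanked by quaternary C1 and C5–OMs, is far slower and stays free for the key step.

**Step 12**
Reactants: 17 cis-decalin hydroxy mesylate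
Product: 19 trans-fused hydroazulen-6-one (4β-OTES, 5α-H, 10α-OTBS, C8=C9), via potassium alkoxide 18 (not isolated)
Conditions: KOtBu (1.05 equiv), THF, −40 → 0 °C; cold pH 7 phosphate buffer
Reagents that add atoms: none
Why: KOtBu removes the only hydroxyl proton, and alkoxide 18 pushes the C6–C1 σ bond, which is antiperiplanar to the equatorial C5–OMs bond, onto the rear of C5 in a concerted 1,2-shift that expels mesylate and leaves the C6 ketone. The closest known reaction type is the base-induced semipinacol (pinacol-type) rearrangement of decalin 1,2-diol monosulfonates to hydroazulenones. Neither ring is closed by cyclisation: the cyclopentane (C1–C5) arises by contraction of ring B and the cycloheptenone (C1, C5–C10) by the matching one-carbon expansion of ring A, both through the single new C1–C5 bond. C5 is the only new stereocentre and is fixed by stereospecific inversion (5β-OMs becomes 5α-H) while C1 migrates with retention, so the fusion can only be trans. The step needs C1 rather than C7 to migrate, and three things secure this: the conformer with an axial mesylate (which would align C6–C7) suffers a syn-diaxial clash between OMs and the angular methyl, potassium bridging of the syn-axial O4 and O6 favours the reactive conformer, and the fully substituted C1 is the better migrating group. One equivalent of base, low temperature and a cold buffered quench keep 19 from enolising, which would otherwise allow C5 epimerisation, loss of the C4 silyloxy group and conjugation of the C8=C9 bond.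

**Step 13**
Reactants: 19 trans-fused hydroazulen-6-one
Product: 20 4β-hydroxy-10α-(TBS-oxy)hydroazulen-6-one
Conditions: HF·pyridine, pyridine, THF, 0 °C
Reagents that add atoms: none
Why: Selective desilylation: a triethylsilyl ether is cleaved by buffered HF·pyridine much faster than the hindered TBS ether, and the non-basic medium avoids dehydration or retro-aldol cleavage of the β-hydroxy ketone.

**Step 14**
Reactants: 20 4β-hydroxy-10α-(TBS-oxy)hydroazulen-6-one
Product: 21 4β-acetoxy-10α-(TBS-oxy)hydroazulen-6α-ol
Conditions: SmI2 (0.3 equiv), MeCHO (6 equiv), THF, −10 °C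
Reagents that add atoms: acetaldehyde, CC=O
Why: Evans–Tishchenko reduction: the 4β-OH forms a samarium-bound hemiacetal with acetaldehyde whose hydride is transferred intramolecularly to the β face of C6, which sets the 6α-OH (1,3-anti to O4) and at the same time marks O4 as its acetate.

**Step 15**
Reactants: 21 4β-acetoxy-10α-(TBS-oxy)hydroazulen-6α-ol
Product: 22 4β-acetoxy-6α-(TES-oxy)-10α-(TBS-oxy)hydroazulene
Conditions: TESOTf, 2,6-lutidine, CH2Cl2, −78 °C
Reagents that add atoms: triethylsilyl triflate, CC[Si](CC)(CC)OS(=O)(=O)C(F)(F)F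
Why: Silyl ether formation at the single free hydroxyl gives a C6 protecting group that is orthogonal to the acetate and more labile than the C10 TBS ether.

**Step 16**
Reactants: 22 4β-acetoxy-6α-(TES-oxy)-10α-(TBS-oxy)hydroazulene
Product: 23 6α-(TES-oxy)-10α-(TBS-oxy)hydroazulen-4β-ol
Conditions: K2CO3, MeOH, 0 °C → rt
Reagents that add atoms: none
Why: Base-catalysed methanolysis (transesterification) removes the acetate, both silyl ethers tolerate K2CO3 in methanol, and the trans disposition of O4 and O6 disfavours silyl migration.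

**Step 17**
Reactants: 23 6α-(TES-oxy)-10α-(TBS-oxy)hydroazulen-4β-ol
Product: 24 6α-(TES-oxy)-10α-(TBS-oxy)hydroazulen-4-one
Conditions: Dess–Martin periodinane, CH2Cl2, 0 °C → rt
Reagents that add atoms: none
Why: Dess–Martin oxidation under neutral conditions gives the cyclopentanone without epimerising C5 or eliminating the β-silyloxy group.

**Step 18**
Reactants: 24 6α-(TES-oxy)-10α-(TBS-oxy)hydroazulen-4-one; 25 isopropylmagnesium chloride
Product: 26 4α-isopropyl-6α-(TES-oxy)-10α-(TBS-oxy)hydroazulen-4β-ol
Conditions: iPrMgCl, CeCl3 (dried), THF, −78 °C; aq NH4Cl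
Reagents that add atoms: isopropylmagnesium chloride, CC(C)[Mg]Cl
Why: Organocerium 1,2-addition: the weakly basic isopropylcerium reagent suppresses enolisation, β-elimination and β-hydride reduction, and it attacks the cyclopentanone from the α face because the β face is screened by the 1,3-related angular methyl (as with D-ring ketones of steroids), giving 4β-OH/4α-iPr.

**Step 19**
Reactants: 26 4α-isopropyl-6α-(TES-oxy)-10α-(TBS-oxy)hydroazulen-4β-ol
Product: 27 4α-isopropyl-10α-(TBS-oxy)hydroazulene-4β,6α-diol
Conditions: HF·pyridine, pyridine, THF, 0 °C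
Reagents that add atoms: none
Why: Selective desilylation: the TES ether falls well before the neopentylic allylic TBS ether, and the tertiary alcohol is inert.

**Step 20**
Reactants: 27 4α-isopropyl-10α-(TBS-oxy)hydroazulene-4β,6α-diol; 28 4-methoxybenzoyl chloride
Product: 29 6α-(4-methoxybenzoyloxy)-4α-isopropyl-10α-(TBS-oxy)hydroazulen-4β-ol
Conditions: 4-MeOC6H4COCl, DMAP, Et3N, CH2Cl2, rt
Reagents that add atoms: 4-methoxybenzoyl chloride, COc1ccc(C(Cl)=O)cc1
Why: DMAP-catalysed esterification with the acid chloride (nucleophilic catalysis) occurs at the only secondary hydroxyl with retention at C6, since the tertiary C4–OH does not acylate.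

**Step 21**
Reactants: 29 6α-(4-methoxybenzoyloxy)-4α-isopropyl-10α-(TBS-oxy)hydroazulen-4β-ol
Product: 30 target CNP0211568.1
Conditions: Bu4NF, AcOH, THF, rt
Reagents that add atoms: none
Why: Fluoride desilylation buffered with acetic acid frees the 10α-OH without ester migration or hydrolysis and delivers the target.

**Compound list**
1 | (S)-Wieland–Miescher ketone | O=C1CCCC2=CC(=O)CC[C@]12C | starting material
2 | 1-methyl-Δ5(6)-octalin-4β,10β-diol | C1C[C@H](O)[C@@]2(C)CC[C@H](O)C=C2C1 | intermediate
3 | 4β-OTBS octalin-10β-ol | C1C[C@H](O)[C@@]2(C)CC[C@H](O[Si](C)(C)C(C)(C)C)C=C2C1 | intermediate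
4 | 4β-OTBS octalin-10-one | C1CC(=O)[C@@]2(C)CC[C@H](O[Si](C)(C)C(C)(C)C)C=C2C1 | intermediate
5 | lithium C9=C10 enolate of 4 (not isolated) | C1C=C(O[Li])[C@@]2(C)CC[C@H](O[Si](C)(C)C(C)(C)C)C=C2C1 | intermediate
6 | C9 N-tert-butyl-S-phenylsulfilimine of 4 (not isolated) | C1C(S(=NC(C)(C)C)c3ccccc3)C(=O)[C@@]2(C)CC[C@H](O[Si](C)(C)C(C)(C)C)C=C2C1 | intermediate
7 | 4β-OTBS 5(6),8(9)-dien-10-one | C1=CC(=O)[C@@]2(C)CC[C@H](O[Si](C)(C)C(C)(C)C)C=C2C1 | intermediate
8 | lithium enolate after C8 methylation (not isolated) | CC1C=C(O[Li])[C@@]2(C)CC[C@H](O[Si](C)(C)C(C)(C)C)C=C2C1 | intermediate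
9 | C9 sulfilimine of the 8-methyl ketone (not isolated) | CC1C(S(=NC(C)(C)C)c3ccccc3)C(=O)[C@@]2(C)CC[C@H](O[Si](C)(C)C(C)(C)C)C=C2C1 | intermediate
10 | 4β-OTBS 8-methyl-5(6),8(9)-dien-10-one | CC1=CC(=O)[C@@]2(C)CC[C@H](O[Si](C)(C)C(C)(C)C)C=C2C1 | intermediate
11 | 4β-hydroxy 8-methyl-5(6),8(9)-dien-10-one | CC1=CC(=O)[C@@]2(C)CC[C@H](O)C=C2C1 | intermediate
12 | 5β,6β-osmate ester, TMEDA chelate (not isolated) | CC1=CC(=O)[C@@]2(C)CC[C@H](O)[C@H](O[Os-2]4(=O)(=O)([N+](C)(C)CC[N+]4(C)C)O3)[C@@]23C1 | intermediate
13 | cis-decalin 4β,5β,6β-triol 8-en-10-one | CC1=CC(=O)[C@@]2(C)CC[C@H](O)[C@H](O)[C@@]2(O)C1 | intermediate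
14 | 4β-OTES 5β,6β-diol 8-en-10-one | CC1=CC(=O)[C@@]2(C)CC[C@H](O[Si](CC)(CC)CC)[C@H](O)[C@@]2(O)C1 | intermediate
15 | 4β-OTES 5β-OMs 6β-OH 8-en-10-one | CC1=CC(=O)[C@@]2(C)CC[C@H](O[Si](CC)(CC)CC)[C@H](OS(C)(=O)=O)[C@@]2(O)C1 | intermediate
16 | 4β-OTES 5β-OMs 8-ene-6β,10α-diol | CC1=C[C@@H](O)[C@@]2(C)CC[C@H](O[Si](CC)(CC)CC)[C@H](OS(C)(=O)=O)[C@@]2(O)C1 | intermediate
17 | cis-decalin hydroxy mesylate (key-step precursor) | CC1=C[C@@H](O[Si](C)(C)C(C)(C)C)[C@@]2(C)CC[C@H](O[Si](CC)(CC)CC)[C@H](OS(C)(=O)=O)[C@@]2(O)C1 | intermediate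
18 | potassium C6 alkoxide of 17 (not isolated) | CC1=C[C@@H](O[Si](C)(C)C(C)(C)C)[C@@]2(C)CC[C@H](O[Si](CC)(CC)CC)[C@H](OS(C)(=O)=O)[C@@]2([O-])C1.[K+] | intermediate
19 | trans-fused hydroazulen-6-one (key-step product) | O=C1CC(C)=C[C@@H](O[Si](C)(C)C(C)(C)C)[C@@]2(C)CC[C@H](O[Si](CC)(CC)CC)[C@H]12 | intermediate
20 | 4β-hydroxy-10α-OTBS hydroazulen-6-one | O=C1CC(C)=C[C@@H](O[Si](C)(C)C(C)(C)C)[C@@]2(C)CC[C@H](O)[C@H]12 | intermediate
21 | 4β-acetoxy-10α-OTBS hydroazulen-6α-ol | O[C@H]1CC(C)=C[C@@H](O[Si](C)(C)C(C)(C)C)[C@@]2(C)CC[C@H](OC(C)=O)[C@H]12 | intermediate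
22 | 4β-acetoxy-6α-OTES-10α-OTBS hydroazulene | CC[Si](CC)(CC)O[C@H]1CC(C)=C[C@@H](O[Si](C)(C)C(C)(C)C)[C@@]2(C)CC[C@H](OC(C)=O)[C@H]12 | intermediate
23 | 6α-OTES-10α-OTBS hydroazulen-4β-ol | CC[Si](CC)(CC)O[C@H]1CC(C)=C[C@@H](O[Si](C)(C)C(C)(C)C)[C@@]2(C)CC[C@H](O)[C@H]12 | intermediate
24 | 6α-OTES-10α-OTBS hydroazulen-4-one | CC[Si](CC)(CC)O[C@H]1CC(C)=C[C@@H](O[Si](C)(C)C(C)(C)C)[C@@]2(C)CCC(=O)[C@H]12 | intermediate
25 | isopropylmagnesium chloride | CC(C)[Mg]Cl | starting material
26 | 4α-isopropyl-6α-OTES-10α-OTBS hydroazulen-4β-ol | CC[Si](CC)(CC)O[C@H]1CC(C)=C[C@@H](O[Si](C)(C)C(C)(C)C)[C@@]2(C)CC[C@@](O)(C(C)C)[C@H]12 | intermediate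
27 | 4α-isopropyl-10α-OTBS hydroazulene-4β,6α-diol | O[C@H]1CC(C)=C[C@@H](O[Si](C)(C)C(C)(C)C)[C@@]2(C)CC[C@@](O)(C(C)C)[C@H]12 | intermediate
28 | 4-methoxybenzoyl chloride | COc1ccc(C(Cl)=O)cc1 | starting material
29 | 6α-anisate 10α-OTBS 4β-ol | COc1ccc(C(=O)O[C@H]2CC(C)=C[C@@H](O[Si](C)(C)C(C)(C)C)[C@@]3(C)CC[C@@](O)(C(C)C)[C@H]23)cc1 | intermediate
30 | CNP0211568.1 | COc1ccc(C(=O)O[C@H]2CC(C)=C[C@@H](O)[C@@]3(C)CC[C@@](O)(C(C)C)[C@H]23)cc1 | target

Total step count: 21. Longest linear sequence: 21 steps (from 1; the route is fully linear).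

**Steps most likely to fail**

1. **Step 12 (key step).**
   - What may go wrong: the reaction may run through the conformer with an axial mesylate, so that C7 migrates instead of C1. Residual base may also enolise the newly formed ketone, followed by epimerisation at C5, loss of the C4 silyloxy group or conjugation of the alkene.
   - Fallback: this sets out from 17 and replaces the anionic push by a Lewis-acid pull with reductive interception. Et3Al (CH2Cl2, −78 °C) forms the aluminium alkoxide and activates the sulfonate. iBu2AlH added to the same flask then reduces the ketone as it is released, giving the 4β-OTES-10α-OTBS hydroazulen-6β-ol F1, whose C6 configuration is of no consequence. Dess–Martin oxidation under neutral conditions comes back to the route at 19.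

2. **Step 7.**
   - What may go wrong: facial selectivity may be poor, because the angular methyl shields the β face of C5=C6 and may outweigh hydrogen-bond delivery. The osmate cleavage may also be slow enough to expose the β-hydroxy enone to acid for too long.
   - Fallback: this sets out from 10 and uses a Woodward cis-hydroxylation, which places the diol on the more hindered face by double inversion. I2 and AgOAc in AcOH attack the open α face and give the trans-iodoacetate F2, drawn as the Markovnikov isomer (either regioisomer converges). Silver-assisted acetate participation in wet AcOH then gives the 4β-OTBS 5β-acetoxy-6β-hydroxy enone F3. Methanolic HCl strips the silyl and acetyl groups and comes back to the route at 13.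

3. **Step 18.**
   - What may go wrong: enolisation, β-hydride reduction or sluggish addition of the branched nucleophile at the hindered β-silyloxy cyclopentanone, and erosion of α-face selectivity by the neighbouring 6α-silyloxy group.
   - Fallback: this sets out from 24 and adds the smaller sp2 nucleophile isopropenylmagnesium bromide with CeCl3 (THF, −78 °C). This nucleophile has no β-hydrogen to transfer, and it gives the 4α-isopropenyl-4β-ol F4. Chemoselective hydrogenation of the 1,1-disubstituted alkene with RhCl(PPh3)3 and H2 leaves the trisubstituted C8=C9 bond alone and comes back to the route at 26.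

**Further compounds**
F1 | step 12 | 4β-OTES-10α-OTBS hydroazulen-6β-ol | O[C@@H]1CC(C)=C[C@@H](O[Si](C)(C)C(C)(C)C)[C@@]2(C)CC[C@H](O[Si](CC)(CC)CC)[C@H]12
F2 | step 7 | 4β-OTBS 5α-iodo-6β-acetoxy 8-en-10-one | CC1=CC(=O)[C@@]2(C)CC[C@H](O[Si](C)(C)C(C)(C)C)[C@@H](I)[C@@]2(OC(C)=O)C1
F3 | step 7 | 4β-OTBS 5β-acetoxy-6β-hydroxy 8-en-10-one | CC1=CC(=O)[C@@]2(C)CC[C@H](O[Si](C)(C)C(C)(C)C)[C@H](OC(C)=O)[C@@]2(O)C1
F4 | step 18 | 4α-isopropenyl-6α-OTES-10α-OTBS hydroazulen-4β-ol | CC[Si](CC)(CC)O[C@H]1CC(C)=C[C@@H](O[Si](C)(C)C(C)(C)C)[C@@]2(C)CC[C@@](O)(C(C)=C)[C@H]12
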